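The route rests on reading the C7–C1–C2 corner of the cyclohexane ring as a 2,3-epoxy alcohol opened at its distal carbon. That corner is the quaternary carbinol C1 carrying the C7 hydroxymethyl, with a trans oxygen on C2. One epoxidation of the C1=C2 alkene, catalysed by Ti(OiPr)4 and diethyl tartrate and steered by the C7 hydroxyl, fixes C1 and so the absolute configuration of the series. Its substrate is an achiral cyclohexenylmethanol whose future C6 carbinol is masked as an ethylene ketal. After anti opening at C2, a trans-fused C1/C2 acetonide freezes the chair with C7 axial. C5 (enolate hydroxylation) and C6 (hydride addition) then follow under substrate control.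

Key step: step 4

Numbering (target locants, used for all compounds): C1 is the ring carbon bearing OH and the C7H2O arm. C2 is the neighbouring CHOH, C3 and C4 are CH2, C5 is CH–OBz, and C6 is the CHOH between C5 and C1. With the ring drawn flat and numbered clockwise, O1 and O5 point up; C7, O2 and O6 point down. In these locants the target is (1S,2R,5R,6S).

Assumption: the empirical enantioface rule of the Ti(OiPr)4/tartrate epoxidation is taken to hold for 8 although the geminal substituent C6 is a ketal carbon. If the sense of induction proved opposite, the antipodal tartrate would be used.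

Step 1
Reactants: 1 cyclohex-2-en-1-one
Product: 3 2-bromocyclohex-2-en-1-one, via dibromoketone 2 (not isolated)
Conditions: Br2 (1.05 equiv), CH2Cl2, 0 °C; then Et3N (1.6 equiv), 0 °C → rt
Reagents that add atoms: bromine, BrBr
Why: Bromination–dehydrobromination: bromine adds across the enone C=C and the amine removes the acidic α-hydrogen with loss of the β-bromide, leaving bromine on the carbon that becomes C1; no stereocentre survives.

Step 2
Reactants: 3 2-bromocyclohex-2-en-1-one; 4 ethylene glycol
Product: 5 6-bromo-1,4-dioxaspiro[4.5]dec-6-ene
Conditions: HOCH2CH2OH (3 equiv), p-TsOH·H2O (cat.), benzene, reflux, Dean–Stark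
Reagents that add atoms: ethylene glycol (4), OCCO
Why: Acid-catalysed ketalisation with azeotropic removal of water; as is usual for 2-haloenones the double bond stays at C1=C2, and the ketal shields C6 from the organolithium of the next step.

Step 3
Reactants: 5 6-bromo-1,4-dioxaspiro[4.5]dec-6-ene; 6 formaldehyde
Product: 8 (1,4-dioxaspiro[4.5]dec-6-en-6-yl)methanol, via vinyllithium 7 (not isolated)
Conditions: n-BuLi (1.1 equiv), THF, −78 °C; HCHO gas (cracked paraformaldehyde), −78 °C → rt; H2O
Reagents that add atoms: formaldehyde (6), C=O
Why: Bromine–lithium exchange gives an α-ketovinyl anion equivalent whose 1,2-addition to monomeric formaldehyde forms the C1–C7 bond; the product is achiral.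

Step 4
Reactants: 8 (1,4-dioxaspiro[4.5]dec-6-en-6-yl)methanol
Product: 9 [(1'S,6'S)-spiro[1,3-dioxolane-2,2'-[7]oxabicyclo[4.1.0]heptan]-1'-yl]methanol (route locants 1S,2S; oxirane on the upper face)
Conditions: Ti(OiPr)4 (10 mol %), L-(+)-diethyl tartrate (13 mol %), t-BuOOH (2 equiv, anhydrous), 4 Å MS, CH2Cl2, −20 °C
Reagents that add atoms: tert-butyl hydroperoxide, CC(C)(C)OO
Why: The C7 alkoxide and the hydroperoxide exchange onto the complex formed from Ti(OiPr)4 and the tartrate, and the metal-activated peroxide oxygen passes in one concerted syn event to C1=C2, making the C1–O and C2–O bonds together. This is the Sharpless asymmetric epoxidation in its catalytic molecular-sieve form, established for 2,3-disubstituted allylic alcohols such as 1-cyclohexenylmethanols. The only ring closed is the three-membered oxirane, formed by oxygen-atom transfer and necessarily cis-fused to the six-membered ring, so no ring of the target is formed. Because 8 is achiral, both C1 and C2 are set by the tartrate alone: L-(+)-diethyl tartrate, the enantiomer that turns (E)-2-alken-1-ols into (2S,3S)-epoxides, should take the face leading to (1S,2S)-9 once C6 stands for the geminal hydrogen and C3 for the E substituent. The selectivity needed is enantioface selectivity, and the substrate supports it with a free primary carbinol for binding, only hydrogen cis to C7 on C2, a single alkene and a compact five-membered ketal at C6. Only the C1–O bond persists to the target, since C2–O is replaced with inversion in step 5.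

Step 5
Reactants: 9 epoxy alcohol (1S,2S); 10 benzoic acid
Product: 12 [(6S,7R)-6,7-dihydroxy-1,4-dioxaspiro[4.5]decan-6-yl]methyl benzoate, via C2-benzoate 11 (not isolated)
Conditions: Ti(OiPr)4 (1.5 equiv), PhCO2H (1.5 equiv), CH2Cl2, rt; aq. tartaric acid work-up; crude, 1,8-diazabicyclo[5.4.0]undec-7-ene (0.2 equiv), toluene, 40 °C
Reagents that add atoms: benzoic acid (10), OC(=O)c1ccccc1
Why: Titanium-assisted opening of a 2,3-epoxy alcohol: binding of O7 and the oxirane oxygen to Ti(OiPr)4 sends benzoate to the distal secondary C2 in an anti, trans-diaxial SN2 sense, which inverts C2 to R and leaves C1–O intact (attack at the quaternary, ketal-flanked C1 would lead into the mirror-image series and is disfavoured sterically and electronically), and the base-catalysed O2→O7 acyl migration through a six-membered orthoacid, possible because O2 and C7 are cis, then moves the ester to the less crowded primary position as in O4→O6 benzoyl shifts of hexopyranosides.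

Step 6
Reactants: 12 C7-benzoate diol ketal
Product: 13 [(1S,2R)-1,2-dihydroxy-6-oxocyclohexyl]methyl benzoate
Conditions: 1 M aq. HCl–THF (1:2), 40 °C
Reagents that add atoms: water, O
Why: Acid-catalysed ketal hydrolysis, placed here because no acid-labile group is yet present, so the inductively deactivated α-oxygenated ketal can be forced; the benzoate and both carbinols tolerate aqueous acid, and quaternary C1 offers no hydrogen for β-elimination of O2 or O7.

Step 7
Reactants: 13 dihydroxy ketone
Product: 14 [(3aS,7aR)-2,2-dimethyl-4-oxohexahydro-1,3-benzodioxol-3a-yl]methyl benzoate (trans-fused)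
Conditions: 2-methoxypropene (3 equiv), camphor-10-sulfonic acid (5 mol %), CH2Cl2, 0 °C → rt; Et3N quench
Reagents that add atoms: 2-methoxypropene, COC(C)=C
Why: Acetonide formation by acid-catalysed transacetalisation; the only diol is the trans C1/C2 pair, which can be bridged only with both oxygens equatorial, so the trans-fused dioxolane freezes the chair in which C7 is axial without touching a stereocentre.

Step 8
Reactants: 14 acetonide ketone
Product: 16 [(3aS,5R,7aR)-5-hydroxy-2,2-dimethyl-4-oxohexahydro-1,3-benzodioxol-3a-yl]methyl benzoate, via potassium enolate 15 (not isolated)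
Conditions: KN(SiMe3)2 (1.15 equiv), THF, −78 °C; 2-(phenylsulfonyl)-3-phenyloxaziridine (1.4 equiv), −78 °C; AcOH quench
Reagents that add atoms: 2-(phenylsulfonyl)-3-phenyloxaziridine, O=S(=O)(N1OC1c1ccccc1)c1ccccc1
Why: Davis enolate hydroxylation: only C5 carries enolisable hydrogens because C1 is quaternary, and in the locked half-chair the axial C7H2OBz arm screens the lower face, so oxygen should arrive from above to give the equatorial (5R) carbinol, which is also the thermodynamically preferred epimer.

Step 9
Reactants: 16 hydroxy ketone
Product: 17 [(3aS,5R,7aR)-5-(benzoyloxy)-2,2-dimethyl-4-oxohexahydro-1,3-benzodioxol-3a-yl]methyl benzoate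
Conditions: BzCl (1.3 equiv), pyridine, 4-(dimethylamino)pyridine (cat.), CH2Cl2, 0 °C → rt
Reagents that add atoms: benzoyl chloride, O=C(Cl)c1ccccc1
Why: Nucleophile-catalysed O-acylation of the only free hydroxyl; C5 is not involved in bond breaking, and any base-induced epimerisation could only return to the favoured equatorial ester.

Step 10
Reactants: 17 dibenzoate ketone
Product: 18 [(3aR,4S,5R,7aR)-5-(benzoyloxy)-4-hydroxy-2,2-dimethylhexahydro-1,3-benzodioxol-3a-yl]methyl benzoate
Conditions: NaBH4, CeCl3·7H2O, MeOH–CH2Cl2, −78 °C; AcOH quench
Reagents that add atoms: none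
Why: Luche reduction: in the locked chair hydride should add along the axial trajectory on the upper face, anti to the axial C7 arm on neighbouring C1, giving the equatorial (6S) alcohol trans to O5 and O1, while the low temperature and the weakly acidic CeCl3/MeOH medium hold back O5→O6 benzoyl migration.

Step 11
Reactants: 18 acetonide alcohol
Product: 19 [(1S,2S,3R,6R)-3-(benzoyloxy)-1,2,6-trihydroxycyclohexyl]methyl benzoate (route locants 1S,2R,5R,6S; the target)
Conditions: AcOH–H2O (4:1), 45 °C
Reagents that add atoms: none
Why: Acid-catalysed acetal hydrolysis; the strained trans-fused dioxolane should cleave under conditions mild enough to keep both benzoates in place, and the acidic medium disfavours acyl migration, so no stereocentre is affected.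

Compound list
1 | cyclohex-2-en-1-one | O=C1C=CCCC1 | starting material
2 | 2,3-dibromocyclohexan-1-one (racemic) | O=C1CCCC(Br)C1Br | intermediate
3 | 2-bromocyclohex-2-en-1-one | O=C1CCCC=C1Br | intermediate
4 | ethylene glycol | OCCO | starting material
5 | 6-bromo-1,4-dioxaspiro[4.5]dec-6-ene | BrC1=CCCCC12OCCO2 | intermediate
6 | formaldehyde (from paraformaldehyde) | C=O | starting material
7 | (1,4-dioxaspiro[4.5]dec-6-en-6-yl)lithium | [Li]C1=CCCCC12OCCO2 | intermediate
8 | (1,4-dioxaspiro[4.5]dec-6-en-6-yl)methanol | OCC1=CCCCC12OCCO2 | intermediate
9 | [(1'S,6'S)-spiro[1,3-dioxolane-2,2'-[7]oxabicyclo[4.1.0]heptan]-1'-yl]methanol | OC[C@]1(O2)[C@@H]2CCCC13OCCO3 | intermediate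
10 | benzoic acid | OC(=O)c1ccccc1 | starting material
11 | (6S,7R)-6-hydroxy-6-(hydroxymethyl)-1,4-dioxaspiro[4.5]decan-7-yl benzoate | OC[C@]1(O)[C@H](OC(=O)c2ccccc2)CCCC13OCCO3 | intermediate
12 | [(6S,7R)-6,7-dihydroxy-1,4-dioxaspiro[4.5]decan-6-yl]methyl benzoate | O=C(OC[C@]1(O)[C@H](O)CCCC12OCCO2)c1ccccc1 | intermediate
13 | [(1S,2R)-1,2-dihydroxy-6-oxocyclohexyl]methyl benzoate | O=C(OC[C@]1(O)[C@H](O)CCCC1=O)c1ccccc1 | intermediate
14 | [(3aS,7aR)-2,2-dimethyl-4-oxohexahydro-1,3-benzodioxol-3a-yl]methyl benzoate | O=C(OC[C@]12OC(C)(C)O[C@@H]1CCCC2=O)c1ccccc1 | intermediate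
15 | potassium C5=C6 enolate of 14 | O=C(OC[C@]12OC(C)(C)O[C@@H]1CCC=C2[O-])c1ccccc1.[K+] | intermediate
16 | [(3aS,5R,7aR)-5-hydroxy-2,2-dimethyl-4-oxohexahydro-1,3-benzodioxol-3a-yl]methyl benzoate | O=C(OC[C@]12OC(C)(C)O[C@@H]1CC[C@@H](O)C2=O)c1ccccc1 | intermediate
17 | [(3aS,5R,7aR)-5-(benzoyloxy)-2,2-dimethyl-4-oxohexahydro-1,3-benzodioxol-3a-yl]methyl benzoate | O=C(OC[C@]12OC(C)(C)O[C@@H]1CC[C@@H](OC(=O)c3ccccc3)C2=O)c1ccccc1 | intermediate
18 | [(3aR,4S,5R,7aR)-5-(benzoyloxy)-4-hydroxy-2,2-dimethylhexahydro-1,3-benzodioxol-3a-yl]methyl benzoate | O=C(OC[C@]12OC(C)(C)O[C@@H]1CC[C@@H](OC(=O)c3ccccc3)[C@@H]2O)c1ccccc1 | intermediate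
19 | [(1S,2S,3R,6R)-3-(benzoyloxy)-1,2,6-trihydroxycyclohexyl]methyl benzoate | O=C(OC[C@]1(O)[C@H](O)CC[C@@H](OC(=O)c2ccccc2)[C@@H]1O)c1ccccc1 | target

Total step count: 11. Longest linear sequence: 11 (fully linear from 1).

Steps most likely to fail

**Step 4.** Turnover may be slow and enantioface discrimination eroded. The fully substituted, Lewis-basic ketal carbon C6 sits geminal to the carbinol arm; it may crowd the bound alkene or compete for titanium. The fallback gives up metal-alkoxide direction and epoxidises 8 with a chiral dioxirane (Shi epoxidation). The catalyst is 1,2:4,5-di-O-isopropylidene-β-L-erythro-2,3-hexodiulo-2,6-pyranose, the L-fructose-derived enantiomer that gives (S,S)-epoxides from trisubstituted olefins. The conditions are KHSO5 (as 2KHSO5·KHSO4·K2SO4), K2CO3 buffer and MeCN–dimethoxymethane–water at 0 °C, a method known for trisubstituted olefins that carry a free hydroxyl. It sets out from 8 and comes back at 9, and it makes no new compound (F0).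

**Step 5.** Attack at C2 may be slow, because the incoming benzoate runs syn-axial to one ketal oxygen. During a long reaction the ester may be partly lost to isopropoxide on titanium, and the O2→O7 migration may stop at an equilibrium mixture. The fallback no longer relies on where the ester sits.
- The opening is pushed to full conversion.
- The crude ester mixture containing 11 is methanolysed (K2CO3, MeOH, 0 °C → rt) to the triol (6S,7R)-6-(hydroxymethyl)-1,4-dioxaspiro[4.5]decane-6,7-diol F1.
- The primary C7 hydroxyl of F1 is benzoylated kinetically in preference to the secondary C2 and tertiary C1 hydroxyls (BzCl 1.05 equiv, 2,4,6-collidine, CH2Cl2, −40 °C).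

This fallback sets out from 11 and comes back at 12.

**Step 10.** Hydride may be delivered from the lower face, a trajectory that the two flanking equatorial oxygens favour electronically. The O5 benzoyl group may also migrate to the new O6 alkoxide. The fallback reverses the order of acylation and reduction.
- Setting out from 16, the free C5 hydroxyl binds Me4NBH(OAc)3 (MeCN–AcOH, −30 °C, Evans–Saksena reduction).
- Hydride is handed over on the open upper face under acidic, migration-free conditions, giving the trans-diol [(3aR,4S,5R,7aR)-4,5-dihydroxy-2,2-dimethylhexahydro-1,3-benzodioxol-3a-yl]methyl benzoate F2.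
- The C5 hydroxyl, next to a CH2, is benzoylated in preference to the C6 hydroxyl, which is wedged between C5 and quaternary C1 (BzCl 1.05 equiv, pyridine, CH2Cl2, −20 °C).

This fallback comes back to the route at 18.

Further compounds
F0 | step 4 | none | none
F1 | step 5 | (6S,7R)-6-(hydroxymethyl)-1,4-dioxaspiro[4.5]decane-6,7-diol | OC[C@]1(O)[C@H](O)CCCC12OCCO2
F2 | step 10 | [(3aR,4S,5R,7aR)-4,5-dihydroxy-2,2-dimethylhexahydro-1,3-benzodioxol-3a-yl]methyl benzoate | O=C(OC[C@]12OC(C)(C)O[C@@H]1CC[C@@H](O)[C@@H]2O)c1ccccc1
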